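**Retrosynthetic overview**
- The dihydropyran is the dehydrated hemiketal of a δ-hydroxy ketone, so the pyran C–O bond is made last by cyclodehydration.
- The pyran C5–cyclohexyl C1 bond comes from anodic decarboxylation of a β-hydroxy acid with 1,2-shift of the cyclohexyl group. That acid comes from an aldol between a bromo-δ-lactone enolate and a cyclohexyl methyl ketone.
- The cyclohexane ring is bought as (−)-cis-limonene oxide. Its epoxide sets the ring Br and Cl: diaxial opening by bromide, then a bromonium relay (1,2-Br shift) captured by chloride.
- The pyran C3–Br stereocentre is bought as D-glutamic acid and carried through (R)-2-bromoglutarate into the lactone (gem-dimethyl from MeMgCl).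
- Ring order: cyclohexane (bought) → transient δ-lactone → dihydropyran (last).

Assumption: the single cis isomer of (−)-limonene 1,2-oxide is used. It is the component of the cheap commercial cis/trans mixture that survives the standard amine/water treatment that consumes the trans isomer; I recalled this from memory and did not count it as a step.

**Step 1**
Reactants: 1, (−)-cis-limonene 1,2-oxide [(1S,4S,6R)-1-methyl-4-(prop-1-en-2-yl)-7-oxabicyclo[4.1.0]heptane; epoxide O trans to isopropenyl]
Product: 2, 1-[(1R,3S,6S)-6-methyl-7-oxabicyclo[4.1.0]heptan-3-yl]ethan-1-one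
Conditions: O3, CH2Cl2/MeOH, −78 °C; then Me2S, −78 °C → rt
Reagents that add atoms: ozone, [O-][O+]=O
Why: Ozonolysis cleaves the only C=C (the isopropenyl group) to the methyl ketone while the epoxide and all three stereocentres are untouched.

**Step 2**
Reactants: 2, 1-[(1R,3S,6S)-6-methyl-7-oxabicyclo[4.1.0]heptan-3-yl]ethan-1-one
Product: 3, 1-[(1S,3R,4R)-4-bromo-3-hydroxy-4-methylcyclohexyl]ethan-1-one (tertiary Br cis to acetyl, secondary OH trans; Br and OH trans-diaxial)
Conditions: MgBr2·OEt2 (1.5 equiv), Et2O, −20 → 0 °C; aq. NH4Cl
Reagents that add atoms: magnesium bromide, Br[Mg]Br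
Why: Lewis-acid epoxide opening by bromide at the tertiary carbon with inversion is both Markovnikov and trans-diaxial (Fürst–Plattner) for this epoxide isomer, so the bought epoxide stereocentres fix Br cis and OH trans to the acetyl-bearing carbon.

**Step 3**
Reactants: 3, 1-[(1S,3R,4R)-4-bromo-3-hydroxy-4-methylcyclohexyl]ethan-1-one
Product: 4, 1-[(1S,3S,4S)-3-bromo-4-chloro-4-methylcyclohexyl]ethan-1-one (acetyl, Br and Cl all equatorial, CH3 axial)
Conditions: Ph3P, N-chlorosuccinimide, Et4NCl, MeCN, −20 → 20 °C
Reagents that add atoms: N-chlorosuccinimide, O=C1CCC(=O)N1Cl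
Why: Proposed new method: Appel-type activation turns the axial secondary OH into a leaving group antiperiplanar to the axial tertiary C–Br, so bromine participates to give the bromonium ion on the face cis to the acetyl-bearing carbon, and chloride then opens it anti at the more cationic tertiary carbon; Br therefore ends on C3 and Cl on C4, each with inversion, giving the trans-diequatorial array that direct alkene bromochlorination does not favour; the closest known chemistry is anchimerically assisted substitution of activated trans-2-bromocycloalkanols (bromonium generation and halide capture) and Appel deoxychlorination, not yet shown with a tertiary bromide to give a net 1,2-Br shift and tertiary chlorination.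

**Step 4**
Reactants: 5, D-glutamic acid [(R)-2-aminopentanedioic acid]
Product: 6, (R)-2-bromopentanedioic acid
Conditions: NaNO2, KBr, 2 M aq. HBr, −5 → 0 °C
Reagents that add atoms: potassium bromide, [K+].[Br-] (with hydrogen bromide, Br)
Why: Diazotisation of the α-amino acid proceeds through the α-lactone, so bromide enters with overall retention (double inversion) and the bought stereocentre becomes the C–Br centre.

**Step 5**
Reactants: 6, (R)-2-bromopentanedioic acid
Product: 7, dimethyl (R)-2-bromopentanedioate
Conditions: H2SO4 (cat.), MeOH, rt
Reagents that add atoms: methanol, CO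
Why: Fischer esterification of both acids without chloride or base, so the α-bromo stereocentre is not exchanged or enolised.

**Step 6**
Reactants: 7, dimethyl (R)-2-bromopentanedioate
Product: 8, (R)-5-bromo-6,6-dimethyloxan-2-one
Conditions: MeMgCl (2.1 equiv), CeCl3, THF, −78 → −40 °C; then TsOH (cat.), CH2Cl2, rt
Reagents that add atoms: methylmagnesium chloride, C[Mg]Cl (two methyl groups)
Why: The α-bromo ester is the more electrophilic ester and takes up two methyl groups (Grignard addition), and the resulting tertiary alcohol lactonises onto the remote ester to the six-membered lactone; the C–Br bond is not broken, so configuration is kept.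

**Step 7**
Reactants: 8, (R)-5-bromo-6,6-dimethyloxan-2-one; 4, 1-[(1S,3S,4S)-3-bromo-4-chloro-4-methylcyclohexyl]ethan-1-one
Product: 9, (5R)-5-bromo-3-{1-[(1S,3S,4S)-3-bromo-4-chloro-4-methylcyclohexyl]-1-hydroxyethyl}-6,6-dimethyloxan-2-one (mixture at lactone C3 and at the carbinol carbon)
Conditions: LDA, THF, −78 °C; then 4, −78 °C; AcOH quench at −78 °C
Reagents that add atoms: none
Why: Aldol addition of the lactone lithium enolate to the methyl ketone; the two new stereocentres are formed unselectively but both become sp2 later, and the four stereocentres already present are untouched at −78 °C.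

**Step 8**
Reactants: 9, (5R)-5-bromo-3-{1-[(1S,3S,4S)-3-bromo-4-chloro-4-methylcyclohexyl]-1-hydroxyethyl}-6,6-dimethyloxan-2-one
Product: 10, (5R)-5-bromo-3-[(1S,3S,4S)-3-bromo-4-chloro-4-methylcyclohexyl]-6-hydroxy-6-methylheptan-2-one (mixture at C3)
Conditions: LiOH (1.0 equiv), THF/H2O, 0 °C; then MeOH, graphite anode/Pt cathode, divided cell, 10 mA cm⁻², ca. 2.5 F mol⁻¹, 0 °C
Reagents that add atoms: none (water supplies only H; CO2 is lost)
Why: After lactone opening, non-Kolbe (Hofer–Moest) anodic decarboxylation of the β-hydroxy carboxylate generates a cation next to the carbinol, which triggers a semipinacol 1,2-shift of the cyclohexyl group (secondary alkyl over methyl) with retention at the migrating carbon; this forms the cyclohexyl–C3 bond and the methyl ketone without touching the halogen-bearing stereocentres.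

**Step 9**
Reactants: 10, (5R)-5-bromo-3-[(1S,3S,4S)-3-bromo-4-chloro-4-methylcyclohexyl]-6-hydroxy-6-methylheptan-2-one
Product: 11, laucapyranoid A [(3R)-3-bromo-5-[(1S,3S,4S)-3-bromo-4-chloro-4-methylcyclohexyl]-2,2,6-trimethyl-3,4-dihydro-2H-pyran]
Conditions: PPTS (cat.), toluene, 4 Å MS, 80 °C
Reagents that add atoms: none
Why: Acid-catalysed hemiketalisation by the tertiary OH and dehydration give the thermodynamically preferred tetrasubstituted endocyclic enol ether; both C3 epimers of 10 converge because that carbon becomes sp2.

**Compound list**
1 | (−)-cis-limonene 1,2-oxide, (1S,4S,6R)-1-methyl-4-(prop-1-en-2-yl)-7-oxabicyclo[4.1.0]heptane | CC(=C)[C@H]1CC[C@]2(C)O[C@@H]2C1 | starting material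
2 | 1-[(1R,3S,6S)-6-methyl-7-oxabicyclo[4.1.0]heptan-3-yl]ethan-1-one | CC(=O)[C@H]1CC[C@]2(C)O[C@@H]2C1 | intermediate
3 | 1-[(1S,3R,4R)-4-bromo-3-hydroxy-4-methylcyclohexyl]ethan-1-one | CC(=O)[C@H]1CC[C@@](C)(Br)[C@H](O)C1 | intermediate
4 | 1-[(1S,3S,4S)-3-bromo-4-chloro-4-methylcyclohexyl]ethan-1-one | CC(=O)[C@H]1CC[C@](C)(Cl)[C@@H](Br)C1 | intermediate
5 | D-glutamic acid | N[C@H](CCC(=O)O)C(=O)O | starting material
6 | (R)-2-bromopentanedioic acid | OC(=O)CC[C@@H](Br)C(=O)O | intermediate
7 | dimethyl (R)-2-bromopentanedioate | COC(=O)CC[C@@H](Br)C(=O)OC | intermediate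
8 | (R)-5-bromo-6,6-dimethyloxan-2-one | Br[C@@H]1CCC(=O)OC1(C)C | intermediate
9 | (5R)-5-bromo-3-{1-[(1S,3S,4S)-3-bromo-4-chloro-4-methylcyclohexyl]-1-hydroxyethyl}-6,6-dimethyloxan-2-one (epimer mixture at C3 and carbinol C) | CC(O)([C@H]1CC[C@](C)(Cl)[C@@H](Br)C1)C2C[C@@H](Br)C(C)(C)OC2=O | intermediate
10 | (5R)-5-bromo-3-[(1S,3S,4S)-3-bromo-4-chloro-4-methylcyclohexyl]-6-hydroxy-6-methylheptan-2-one (epimer mixture at C3) | CC(=O)C([C@H]1CC[C@](C)(Cl)[C@@H](Br)C1)C[C@@H](Br)C(C)(C)O | intermediate
11 | laucapyranoid A | CC1=C([C@H]2CC[C@](C)(Cl)[C@@H](Br)C2)C[C@@H](Br)C(C)(C)O1 | target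

**Totals**
Total steps: 9. Longest linear sequence: 6 (1 → 2 → 3 → 4 → 9 → 10 → 11, or 5 → 6 → 7 → 8 → 9 → 10 → 11).

**Three steps most likely to fail**
- **Step 3 (proposed new step).** Chloride may instead open the bromonium at the secondary carbon (the diaxial mode), returning a tertiary bromide/secondary chloride, or the ion may lose a proton. Fallback (known chemistry): make (S)-4-acetyl-1-methylcyclohexene from (S)-limonene (OsO4/NaIO4) and add a BrCl equivalent (NBS/Et4NCl) across the ring alkene. The diaxial adduct is expected to dominate, so 4 would be isolated as the minor trans-diequatorial adduct by chromatography.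
- **Step 8.** Base may close the C5-bromide/C6-alkoxide to an epoxide during lactone opening, and the cation may be trapped by the tertiary OH (tetrahydrofuran) or undergo methyl instead of cyclohexyl shift. Fallback: drive the saponification deliberately to the epoxy acid with excess LiOH and electrolyse that base-stable substrate. Then reopen the epoxide with MgBr2 (tertiary Br/secondary OH) and close the pyran by the same OH-activation/1,2-Br shift as step 3, with the ketone oxygen capturing the tertiary carbon. This costs two extra steps, and Br returns to C3 in its original configuration by double inversion.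
- **Step 7.** The enolate may deprotonate the ketone instead of adding, the aldolate may revert, and the all-equatorial ketone 4 could epimerise at its α-carbon. Fallback: reverse the order. Run the aldol of 8 on the halide-free epoxy ketone 2, then do the MgBr2 opening and the bromonium-relay chlorination on the aldol adduct (the tertiary OH is not activated under Appel conditions), rejoining the route at 9.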